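**Retrosynthetic overview**
1. The target is read as epiafzelechin-(4β→8)-epiafzelechin-(4β→8)-4′-O-methyl-(−)-epigallocatechin. The last C–C bonds are the two interflavan C4–C8 bonds, made by ionising one 4-alkoxy-epiafzelechin block (13) twice, first onto the bottom unit 16 and then onto dimer 17, followed by global debenzylation.
2. The bottom unit keeps the three rings of (−)-epigallocatechin (selective 4′-O-methylation, then benzylation).
3. Both upper units come from one racemic flavan-3-one (11); its C2 and C3 centres are set together by a dynamic kinetic asymmetric reduction.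
4. Key disconnection: C3 of that pyran ring is the carbon of nitromethane, used as a nitronate (masked carbonyl carbon). It is bonded to the aldehyde carbon of 3 (C2–C3) and to the aldehyde carbon of 2 (C3–C4), then unmasked to the ketone.
5. Ring order: A and B rings are bought as arenes; the pyran ring of the upper unit forms in step 2 (O1–C2 by oxa-Michael, then C3–C4 by intramolecular Henry); the three flavan units are then joined bottom-up.

Assumption: (−)-epigallocatechin (from green tea) is taken as a cheap commercial material.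

**Step 1**
Reactants: 1 2,4,6-trihydroxybenzaldehyde
Product: 2 2,4-bis(benzyloxy)-6-hydroxybenzaldehyde
Conditions: BnBr (2.05 equiv), K2CO3 (2.2 equiv), DMF, 0 °C → rt
Reagents that add atoms: benzyl bromide, BrCc1ccccc1
Why: Williamson etherification benzylates the para-OH and one ortho-OH, while the remaining ortho-OH, hydrogen-bonded to the formyl group, is the least acidic and least nucleophilic and stays free.

**Step 2**
Reactants: 3 4-(benzyloxy)benzaldehyde; 4 nitromethane; 2 2,4-bis(benzyloxy)-6-hydroxybenzaldehyde (added in the second stage)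
Product: 8 rac-5,7-bis(benzyloxy)-2-[4-(benzyloxy)phenyl]-3-nitro-2H-chromene, via nitrostyrene 5 (not isolated), via oxa-Michael adduct 6 (not isolated), via nitro-aldol 7 (not isolated)
Conditions: 3, MeNO2 (5 equiv), NH4OAc (0.5 equiv), AcOH, 100 °C, 4 h; strip volatiles; then 2 (0.9 equiv), DABCO (1.0 equiv), MeCN, 60 °C, 24 h (one pot)
Reagents that add atoms: none
Why: The nitromethane carbon acts twice as a nitronate, i.e. a masked-carbonyl (acyl-anion-type) nucleophile: Henry condensation with 3 gives 5, then a DABCO-mediated oxa-Michael/intramolecular Henry/dehydration cascade with 2 closes the pyran ring and forms C3–C4 between two carbonyl-derived carbons, the product being racemic on purpose because C2 is set in step 4.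

**Step 3**
Reactants: 8 rac-5,7-bis(benzyloxy)-2-[4-(benzyloxy)phenyl]-3-nitro-2H-chromene
Product: 11 rac-5,7-bis(benzyloxy)-2-[4-(benzyloxy)phenyl]chroman-3-one, via oxime 9 (not isolated), via imine 10 (not isolated)
Conditions: Fe powder (6 equiv), AcOH/EtOH/H2O, 80 °C, N2
Reagents that add atoms: water, O
Why: Dissolving-metal reduction of the conjugated nitroalkene (a reductive Nef-type unmasking) passes through the oxime and the imine, whose hydrolysis reveals the C3 ketone, while benzyl ethers are inert and no stereocentre has to survive.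

**Step 4**
Reactants: 11 rac-5,7-bis(benzyloxy)-2-[4-(benzyloxy)phenyl]chroman-3-one
Product: 12 (2R,3R)-5,7-bis(benzyloxy)-2-[4-(benzyloxy)phenyl]chroman-3-ol (5,7,4′-tri-O-benzyl-(−)-epiafzelechin)
Conditions: RuCl[(R,R)-TsDPEN](p-cymene) (2 mol %), HCO2H–Et3N (5:2), EtOAc, 40 °C
Reagents that add atoms: none
Why: Proposed new method: Noyori–Ikariya asymmetric transfer hydrogenation run as a dynamic kinetic resolution, in which the C2–H (α to the ketone, benzylic and α to oxygen) racemises through the enol while the chiral Ru–H reduces one enantiomer much faster with hydride arriving anti to the 2-aryl group, so that the 2,3-cis alcohol forms and C2 (R) and C3 (R) are set together; the closest known reactions are the DKR transfer hydrogenation of isoflavanones to cis-isoflavan-4-ols and the cis-selective hydride reduction of benzylated flavan-3-ones, and the (R,R) catalyst is chosen by analogy with α-aryloxy ketones and is exchanged for (S,S) if the first run shows the opposite sense.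

**Step 5**
Reactants: 12 5,7,4′-tri-O-benzyl-(−)-epiafzelechin
Product: 13 (2R,3R,4S)-5,7-bis(benzyloxy)-2-[4-(benzyloxy)phenyl]-4-(2-ethoxyethoxy)chroman-3-ol (4β-ether)
Conditions: DDQ (2 equiv), 2-ethoxyethanol (5 equiv), CH2Cl2, rt
Reagents that add atoms: 2-ethoxyethanol, CCOCCO
Why: DDQ abstracts hydride from C4 (benzylic to the 5,7-dialkoxy A ring) and the alcohol adds to the resulting quinone-methide cation anti to the axial 3-OH, giving the 4β (3,4-trans) ether in a benzylic oxidative etherification, as used for benzylated epicatechin.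

**Step 6**
Reactants: 14 (−)-epigallocatechin
Product: 15 4′-O-methyl-(−)-epigallocatechin
Conditions: MeI (1.05 equiv), K2CO3 (1.0 equiv), DMF, 0 °C → rt, Ar
Reagents that add atoms: iodomethane, CI
Why: Williamson methylation with one equivalent of weak base alkylates the central 4′-OH of the pyrogallol ring first because it is the most acidic phenol (its phenoxide is flanked by two hydrogen-bonding OH groups), the same selectivity seen in methylation of gallates and EGCG, and no stereocentre is touched.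

**Step 7**
Reactants: 15 4′-O-methyl-(−)-epigallocatechin
Product: 16 5,7,3′,5′-tetra-O-benzyl-4′-O-methyl-(−)-epigallocatechin
Conditions: BnBr (4.4 equiv), K2CO3 (5 equiv), DMF, rt, Ar
Reagents that add atoms: benzyl bromide, BrCc1ccccc1
Why: Williamson benzylation caps the four remaining phenols while the secondary 3-OH is not deprotonated by carbonate, and with 4′ already methylated no quinone-methide epimerisation at C2 is possible.

**Step 8**
Reactants: 13 4β-(2-ethoxyethoxy) electrophile; 16 5,7,3′,5′-tetra-O-benzyl-4′-O-methyl-(−)-epigallocatechin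
Product: 17 5,7,4′-tri-O-benzyl-epiafzelechin-(4β→8)-5,7,3′,5′-tetra-O-benzyl-4′-O-methyl-epigallocatechin
Conditions: 16 (3 equiv, excess recovered), TMSOTf (0.2 equiv), CH2Cl2, −78 °C
Reagents that add atoms: none
Why: TMSOTf ionises the 4-alkoxy group of 13 to the A-ring-stabilised C4 cation, which is trapped in a Friedel–Crafts alkylation by C8 (the most nucleophilic position) of excess 16, attack coming anti to the 3-OH to give the 4β (3,4-trans) interflavan bond.

**Step 9**
Reactants: 13 4β-(2-ethoxyethoxy) electrophile; 17 dimer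
Product: 18 5,7,4′-tri-O-benzyl-epiafzelechin-(4β→8)-5,7,4′-tri-O-benzyl-epiafzelechin-(4β→8)-5,7,3′,5′-tetra-O-benzyl-4′-O-methyl-epigallocatechin
Conditions: 17 (2 equiv, excess recovered), TMSOTf (0.2 equiv), CH2Cl2, −78 → −40 °C
Reagents that add atoms: none
Why: The same Lewis-acid Friedel–Crafts flavanylation, in which the C4 cation from 13 attacks the free C8 of the upper unit of 17 (more nucleophilic and less hindered than either C6), again anti to its own 3-OH, giving the second 4β→8 bond.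

**Step 10**
Reactants: 18 decabenzyl trimer
Product: 19 epiafzelechin-(4β→8)-epiafzelechin-(4β→8)-4′-O-methyl-(−)-epigallocatechin (CNP0146516.1)
Conditions: H2 (1 atm), 20% Pd(OH)2/C, THF/MeOH/H2O, rt
Reagents that add atoms: none
Why: Hydrogenolysis over Pearlman's catalyst cleaves all ten O-benzyl groups while the methyl ether, the cyclic benzylic ethers and all eight stereocentres are untouched.

**Compound list**
1 | 2,4,6-trihydroxybenzaldehyde | O=Cc1c(O)cc(O)cc1O | starting material
2 | 2,4-bis(benzyloxy)-6-hydroxybenzaldehyde | O=Cc1c(O)cc(OCc2ccccc2)cc1OCc1ccccc1 | intermediate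
3 | 4-(benzyloxy)benzaldehyde | O=Cc1ccc(OCc2ccccc2)cc1 | starting material
4 | nitromethane | C[N+](=O)[O-] | starting material
5 | (E)-1-(benzyloxy)-4-(2-nitrovinyl)benzene | [O-][N+](=O)/C=C/c1ccc(OCc2ccccc2)cc1 | intermediate
6 | rac-2,4-bis(benzyloxy)-6-{1-[4-(benzyloxy)phenyl]-2-nitroethoxy}benzaldehyde | O=Cc1c(OC(C[N+](=O)[O-])c2ccc(OCc3ccccc3)cc2)cc(OCc2ccccc2)cc1OCc1ccccc1 | intermediate
7 | 5,7-bis(benzyloxy)-2-[4-(benzyloxy)phenyl]-3-nitrochroman-4-ol (racemic, mixture of diastereomers) | OC1c2c(OCc3ccccc3)cc(OCc3ccccc3)cc2OC(c2ccc(OCc3ccccc3)cc2)C1[N+](=O)[O-] | intermediate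
8 | rac-5,7-bis(benzyloxy)-2-[4-(benzyloxy)phenyl]-3-nitro-2H-chromene | [O-][N+](=O)C1=Cc2c(OCc3ccccc3)cc(OCc3ccccc3)cc2OC1c1ccc(OCc2ccccc2)cc1 | intermediate
9 | rac-5,7-bis(benzyloxy)-2-[4-(benzyloxy)phenyl]chroman-3-one oxime | ON=C1Cc2c(OCc3ccccc3)cc(OCc3ccccc3)cc2OC1c1ccc(OCc2ccccc2)cc1 | intermediate
10 | rac-5,7-bis(benzyloxy)-2-[4-(benzyloxy)phenyl]chroman-3-imine | N=C1Cc2c(OCc3ccccc3)cc(OCc3ccccc3)cc2OC1c1ccc(OCc2ccccc2)cc1 | intermediate
11 | rac-5,7-bis(benzyloxy)-2-[4-(benzyloxy)phenyl]chroman-3-one | O=C1Cc2c(OCc3ccccc3)cc(OCc3ccccc3)cc2OC1c1ccc(OCc2ccccc2)cc1 | intermediate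
12 | (2R,3R)-5,7-bis(benzyloxy)-2-[4-(benzyloxy)phenyl]chroman-3-ol (5,7,4′-tri-O-benzyl-(−)-epiafzelechin) | O(Cc1ccccc1)c1ccc(cc1)[C@H]1Oc2cc(OCc3ccccc3)cc(OCc3ccccc3)c2C[C@H]1O | intermediate
13 | (2R,3R,4S)-5,7-bis(benzyloxy)-2-[4-(benzyloxy)phenyl]-4-(2-ethoxyethoxy)chroman-3-ol (4β-ether, trans to 3-OH) | CCOCCO[C@H]1c2c(OCc3ccccc3)cc(OCc3ccccc3)cc2O[C@H](c2ccc(OCc3ccccc3)cc2)[C@@H]1O | intermediate
14 | (−)-epigallocatechin, (2R,3R) | Oc1cc(cc(O)c1O)[C@H]1Oc2cc(O)cc(O)c2C[C@H]1O | starting material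
15 | 4′-O-methyl-(−)-epigallocatechin, (2R,3R) | COc1c(O)cc(cc1O)[C@H]1Oc2cc(O)cc(O)c2C[C@H]1O | intermediate
16 | 5,7,3′,5′-tetra-O-benzyl-4′-O-methyl-(−)-epigallocatechin, (2R,3R) | COc1c(OCc2ccccc2)cc(cc1OCc1ccccc1)[C@H]1Oc2cc(OCc3ccccc3)cc(OCc3ccccc3)c2C[C@H]1O | intermediate
17 | 5,7,4′-tri-O-benzyl-epiafzelechin-(4β→8)-5,7,3′,5′-tetra-O-benzyl-4′-O-methyl-epigallocatechin (both units 2R,3R; interflavan bond trans to the upper 3-OH) | COc1c(OCc2ccccc2)cc([C@H]2Oc3c(c(OCc4ccccc4)cc(OCc4ccccc4)c3[C@H]3c4c(OCc5ccccc5)cc(OCc5ccccc5)cc4O[C@H](c4ccc(OCc5ccccc5)cc4)[C@@H]3O)C[C@H]2O)cc1OCc1ccccc1 | intermediate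
18 | decabenzyl trimer: 5,7,4′-tri-O-benzyl-epiafzelechin-(4β→8)-5,7,4′-tri-O-benzyl-epiafzelechin-(4β→8)-5,7,3′,5′-tetra-O-benzyl-4′-O-methyl-epigallocatechin | COc1c(OCc2ccccc2)cc([C@H]2Oc3c(c(OCc4ccccc4)cc(OCc4ccccc4)c3[C@H]3c4c(OCc5ccccc5)cc(OCc5ccccc5)c([C@H]5c6c(OCc7ccccc7)cc(OCc7ccccc7)cc6O[C@H](c6ccc(OCc7ccccc7)cc6)[C@@H]5O)c4O[C@H](c4ccc(OCc5ccccc5)cc4)[C@@H]3O)C[C@H]2O)cc1OCc1ccccc1 | intermediate
19 | epiafzelechin-(4β→8)-epiafzelechin-(4β→8)-4′-O-methyl-(−)-epigallocatechin (CNP0146516.1) | COc1c(O)cc([C@H]2Oc3c(c(O)cc(O)c3[C@H]3c4c(O)cc(O)c([C@H]5c6c(O)cc(O)cc6O[C@H](c6ccc(O)cc6)[C@@H]5O)c4O[C@H](c4ccc(O)cc4)[C@@H]3O)C[C@H]2O)cc1O | target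

**Step count**
Total: 10 steps (step 2 is a telescoped one-pot). Longest linear sequence: 8 steps (1, 2, 3, 4, 5, 8, 9, 10); the bottom unit (steps 6 and 7) is made in parallel.

**Three steps most likely to fail, with fallbacks**

Step 4 (the dynamic kinetic reduction is unprecedented on a flavan-3-one; sense and level of induction are unproven). The fallback sets out from 11 and comes back at 12. Racemic 11 is reduced with L-Selectride (THF, −78 °C), which is cis-selective on benzylated flavan-3-ones, to racemic cis-5,7,4′-tri-O-benzylflavan-3-ol F1. The enantiomers are separated by preparative chiral SFC to give 12. The unwanted (2S,3S)-5,7,4′-tri-O-benzyl-ent-epiafzelechin F2 is oxidised back to 11 with Dess–Martin periodinane and recycled.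

Step 6 (mono-methylation may spread over the A-ring phenols or over-methylate). The fallback sets out from 14 and comes back at 15. It replaces acidity control by enzyme control: catechol-O-methyltransferase with S-adenosylmethionine (with cofactor regeneration) is the pathway that converts epigallocatechin into its 4′-O-methyl ether. This fallback makes no new compound (F0).

Step 9 (the precious dimer is the nucleophile; the electrophile can self-condense or attack a C6 position). The fallback sets out from 13 and comes back at 19. Compound 13 is brominated at C8 with NBS (CH2Cl2, −78 °C) to the capped electrophile (2R,3R,4S)-8-bromo-5,7-bis(benzyloxy)-2-[4-(benzyloxy)phenyl]-4-(2-ethoxyethoxy)chroman-3-ol F3, which can no longer act as a nucleophile. F3 is coupled 1:1 with 17 (AgOTf, CH2Cl2, −40 °C) to the 8-bromo decabenzyl trimer F4. Hydrogenolysis (H2, Pd(OH)2/C, Et3N, THF/MeOH) removes the bromine together with the ten benzyl groups and gives 19 directly.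

**Further compounds**
F1 | step 4 | racemic cis-5,7-bis(benzyloxy)-2-[4-(benzyloxy)phenyl]chroman-3-ol (1:1 mixture of 2R,3R and 2S,3S) | O(Cc1ccccc1)c1ccc(cc1)[C@H]1Oc2cc(OCc3ccccc3)cc(OCc3ccccc3)c2C[C@H]1O.O(Cc1ccccc1)c1ccc(cc1)[C@@H]1Oc2cc(OCc3ccccc3)cc(OCc3ccccc3)c2C[C@@H]1O
F2 | step 4 | (2S,3S)-5,7-bis(benzyloxy)-2-[4-(benzyloxy)phenyl]chroman-3-ol (5,7,4′-tri-O-benzyl-ent-epiafzelechin) | O(Cc1ccccc1)c1ccc(cc1)[C@@H]1Oc2cc(OCc3ccccc3)cc(OCc3ccccc3)c2C[C@@H]1O
F0 | step 6 | none | none
F3 | step 9 | (2R,3R,4S)-8-bromo-5,7-bis(benzyloxy)-2-[4-(benzyloxy)phenyl]-4-(2-ethoxyethoxy)chroman-3-ol | CCOCCO[C@H]1c2c(OCc3ccccc3)cc(OCc3ccccc3)c(Br)c2O[C@H](c2ccc(OCc3ccccc3)cc2)[C@@H]1O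
F4 | step 9 | 8-bromo (top unit) derivative of decabenzyl trimer 18 | COc1c(OCc2ccccc2)cc([C@H]2Oc3c(c(OCc4ccccc4)cc(OCc4ccccc4)c3[C@H]3c4c(OCc5ccccc5)cc(OCc5ccccc5)c([C@H]5c6c(OCc7ccccc7)cc(OCc7ccccc7)c(Br)c6O[C@H](c6ccc(OCc7ccccc7)cc6)[C@@H]5O)c4O[C@H](c4ccc(OCc5ccccc5)cc4)[C@@H]3O)C[C@H]2O)cc1OCc1ccccc1
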